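**Retrosynthetic overview**
- The 1,2-dioxane is the only ring made and is closed last: C6–O by cobalt-mediated hydroperoxysilylation of a 1,1-disubstituted alkene, O–C3 by SN2 inversion of a (3R)-mesylate.
- C2 and C3 come from an Evans syn-aldol on a C3 aldehyde.
- Key C5–C6 bond: nickel-catalysed reductive union of a ketone-derived enol triflate (C6) with acrolein, whose β-carbon (C5) reacts with reversed polarity as a silyloxyallylnickel homoenolate.
- Ring A is bought as dihydro-β-ionone; its carbinol centre comes from asymmetric epoxidation of the ring alkene, and the transient oxirane is opened again to the allylic alcohol.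

Assumption: the SMILES is read as methyl (2S)-2-[(3S,6R)-6-{2-[(1S)-1-hydroxy-2,2-dimethyl-6-methylidenecyclohexyl]ethyl}-6-methyl-1,2-dioxan-3-yl]propanoate; "C1–C6" below means the ester carbon (C1) through the two peroxide-bearing carbons (C3, C6).

**Step 1**
Reactants: 1 4-(2,6,6-trimethylcyclohex-1-en-1-yl)butan-2-one (dihydro-β-ionone)
Product: 2 4-[(1S,6R)-2,2,6-trimethyl-7-oxabicyclo[4.1.0]heptan-1-yl]butan-2-one
Conditions: Shi ketone (fructose-derived, 0.3 equiv; whichever enantiomer leads to the 1S,6R epoxide), Oxone (2KHSO5·KHSO4·K2SO4), K2CO3, Bu4NHSO4 (cat.), MeCN–CH2(OMe)2 / aq. Na2B4O7 buffer, 0 °C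
Reagents that add atoms: potassium peroxymonosulfate, [K+].[O-]S(=O)(=O)OO
Why: Shi asymmetric epoxidation; the chiral dioxirane attacks the only (electron-rich, tetrasubstituted) alkene through a spiro transition state, with the face chosen by the catalyst enantiomer, which sets (1S,6R).

**Step 2**
Reactants: 2 4-[(1S,6R)-2,2,6-trimethyl-7-oxabicyclo[4.1.0]heptan-1-yl]butan-2-one
Product: 3 4-[(1S)-1-hydroxy-2,2-dimethyl-6-methylidenecyclohexyl]butan-2-one
Conditions: Et2Al(TMP) (3 equiv, from LiTMP and Et2AlCl), toluene, 0 °C to rt; aq. KNaC4H4O6 work-up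
Reagents that add atoms: none
Why: Yamamoto-type epoxide-to-allylic-alcohol isomerisation; the aluminium amide binds the oxirane oxygen and removes a syn β-hydrogen from the least hindered site (the C6 methyl), so the C6–O bond breaks, the exocyclic methylene forms and the oxygen stays on C1 with its configuration (1S) untouched, while the ketone is masked as its aluminium enolate until work-up.

**Step 3**
Reactants: 3 4-[(1S)-1-hydroxy-2,2-dimethyl-6-methylidenecyclohexyl]butan-2-one
Product: 4 4-[(1S)-1-hydroxy-2,2-dimethyl-6-methylidenecyclohexyl]but-1-en-2-yl trifluoromethanesulfonate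
Conditions: LiN(i-Pr)2 (2.2 equiv), THF, −78 °C; PhNTf2 (1.15 equiv), −78 to 0 °C
Reagents that add atoms: N-phenylbis(trifluoromethanesulfonimide), O=S(=O)(N(c1ccccc1)S(=O)(=O)C(F)(F)F)C(F)(F)F
Why: Kinetic enolate O-triflation; after the alkoxide forms, the amide removes a methyl proton of the methyl ketone and the terminal enolate is trapped as the 2-triflyloxy-1-alkene, the very hindered tertiary alkoxide not being sulfonylated.

**Step 4**
Reactants: 4 4-[(1S)-1-hydroxy-2,2-dimethyl-6-methylidenecyclohexyl]but-1-en-2-yl trifluoromethanesulfonate; 5 acrolein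
Product: 7 6-[(1S)-1-hydroxy-2,2-dimethyl-6-methylidenecyclohexyl]-4-methylidenehexanal, via triethylsilyl enol ether 6 (not isolated)
Conditions: NiBr2(dme) (10 mol %), neocuproine (10 mol %), Mn powder (2.5 equiv), Et3SiCl (1.5 equiv), 5 (2 equiv), DMF, 25–40 °C; then AcOH–H2O–THF, 0 °C
Reagents that add atoms: none
Why: Proposed new method: zerovalent nickel inserts into the alkenyl C–OTf bond while acrolein, Et3SiCl and nickel give a 1-(triethylsilyloxy)allylnickel species in which the normally electrophilic β-carbon of the enal is the nucleophilic partner (a homoenolate equivalent); reductive elimination joins it to the equally electrophilic enol-triflate carbon, Mn turns the catalyst over, and the silyl enol ether is hydrolysed to the aldehyde on work-up; closest known reaction type: nickel-catalysed reductive conjugate addition of aryl and alkenyl bromides to enones and enals with chlorosilanes and Mn, together with nickel-catalysed reductive couplings of alkenyl triflates.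

**Step 5**
Reactants: 7 6-[(1S)-1-hydroxy-2,2-dimethyl-6-methylidenecyclohexyl]-4-methylidenehexanal; 8 (4S)-4-benzyl-3-propanoyl-1,3-oxazolidin-2-one
Product: 9 (4S)-4-benzyl-3-[(2S,3R)-3-hydroxy-8-[(1S)-1-hydroxy-2,2-dimethyl-6-methylidenecyclohexyl]-2-methyl-6-methylideneoctanoyl]-1,3-oxazolidin-2-one
Conditions: 8 (1.3 equiv), Bu2BOTf, i-Pr2NEt, CH2Cl2, 0 °C; 7, −78 to 0 °C; KH2PO4/Na2HPO4 buffer (pH 7), MeOH, 30% H2O2, 0 °C
Reagents that add atoms: none
Why: Evans syn-aldol; the Z-boron enolate adds through a Zimmerman–Traxler chair on the face away from the benzyl group, setting C2 (S) and C3 (R) syn to each other (typically >20:1).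

**Step 6**
Reactants: 9 (4S)-4-benzyl-3-[(2S,3R)-3-hydroxy-8-[(1S)-1-hydroxy-2,2-dimethyl-6-methylidenecyclohexyl]-2-methyl-6-methylideneoctanoyl]-1,3-oxazolidin-2-one
Product: 10 methyl (2S,3R)-3-hydroxy-8-[(1S)-1-hydroxy-2,2-dimethyl-6-methylidenecyclohexyl]-2-methyl-6-methylideneoctanoate
Conditions: NaOMe (1.1 equiv), MeOH–CH2Cl2, 0 °C, 15 min; NH4Cl quench
Reagents that add atoms: methanol, CO
Why: Transesterification (methanolysis) at the exocyclic imide carbonyl; short exposure at 0 °C avoids retro-aldol and C2 epimerisation, and the methyl ester is less α-acidic than the imide for the later ring closure.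

**Step 7**
Reactants: 10 methyl (2S,3R)-3-hydroxy-8-[(1S)-1-hydroxy-2,2-dimethyl-6-methylidenecyclohexyl]-2-methyl-6-methylideneoctanoate
Product: 11 methyl (2S,3R)-8-[(1S)-1-hydroxy-2,2-dimethyl-6-methylidenecyclohexyl]-3-(methanesulfonyloxy)-2-methyl-6-methylideneoctanoate
Conditions: MsCl (1.2 equiv), Et3N (1.5 equiv), CH2Cl2, −20 °C
Reagents that add atoms: methanesulfonyl chloride, CS(=O)(=O)Cl
Why: Selective O-sulfonylation of the secondary alcohol (the tertiary carbinol of ring A, flanked by a quaternary and an sp2 carbon, does not react at −20 °C) installs the leaving group with C3 unchanged.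

**Step 8**
Reactants: 11 methyl (2S,3R)-8-[(1S)-1-hydroxy-2,2-dimethyl-6-methylidenecyclohexyl]-3-(methanesulfonyloxy)-2-methyl-6-methylideneoctanoate
Product: 13 methyl (2S)-2-[(3S,6R)-6-{2-[(1S)-1-hydroxy-2,2-dimethyl-6-methylidenecyclohexyl]ethyl}-6-methyl-1,2-dioxan-3-yl]propanoate (CNP0255906.1), via triethylsilyl peroxide 12 (not isolated)
Conditions: Co(thd)2 [bis(2,2,6,6-tetramethylheptane-3,5-dionato)cobalt, 10 mol %], Et3SiH (1.5 equiv), O2 (1 atm), ClCH2CH2Cl, rt; filter, concentrate; Bu4NF (1.1 equiv), THF, −20 to 0 °C; chromatography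
Reagents that add atoms: dioxygen, O=O
Why: Mukaiyama–Isayama hydroperoxysilylation (cobalt hydride H-atom transfer to the unhindered chain alkene in the Markovnikov sense, then O2 trapping of the C6 radical; the ring A methylene next to the fully substituted carbinol is expected to react more slowly) followed by fluoride-triggered desilylation and 6-exo-tet SN2 closure of the peroxide anion on the mesylate, which inverts C3 to (S); the radical step is stereorandom at C6 (about 1:1), so only the (6R) half of 12 gives 13, and the trans-dioxane from the (6S) half is removed by chromatography.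

**Compound list**
1 | 4-(2,6,6-trimethylcyclohex-1-en-1-yl)butan-2-one (dihydro-β-ionone) | CC(=O)CCC1=C(C)CCCC1(C)C | starting material
2 | 4-[(1S,6R)-2,2,6-trimethyl-7-oxabicyclo[4.1.0]heptan-1-yl]butan-2-one | CC1(C)CCC[C@@]2(C)O[C@@]12CCC(C)=O | intermediate
3 | 4-[(1S)-1-hydroxy-2,2-dimethyl-6-methylidenecyclohexyl]butan-2-one | C=C1CCCC(C)(C)[C@@]1(O)CCC(C)=O | intermediate
4 | 4-[(1S)-1-hydroxy-2,2-dimethyl-6-methylidenecyclohexyl]but-1-en-2-yl trifluoromethanesulfonate | C=C1CCCC(C)(C)[C@@]1(O)CCC(=C)OS(=O)(=O)C(F)(F)F | intermediate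
5 | acrolein (prop-2-enal) | C=CC=O | starting material
6 | triethyl({6-[(1S)-1-hydroxy-2,2-dimethyl-6-methylidenecyclohexyl]-4-methylidenehex-1-en-1-yl}oxy)silane (E/Z mixture) | C=C1CCCC(C)(C)[C@@]1(O)CCC(=C)CC=CO[Si](CC)(CC)CC | intermediate
7 | 6-[(1S)-1-hydroxy-2,2-dimethyl-6-methylidenecyclohexyl]-4-methylidenehexanal | C=C1CCCC(C)(C)[C@@]1(O)CCC(=C)CCC=O | intermediate
8 | (4S)-4-benzyl-3-propanoyl-1,3-oxazolidin-2-one | CCC(=O)N1C(=O)OC[C@@H]1Cc2ccccc2 | starting material
9 | (4S)-4-benzyl-3-[(2S,3R)-3-hydroxy-8-[(1S)-1-hydroxy-2,2-dimethyl-6-methylidenecyclohexyl]-2-methyl-6-methylideneoctanoyl]-1,3-oxazolidin-2-one | C=C1CCCC(C)(C)[C@@]1(O)CCC(=C)CC[C@@H](O)[C@H](C)C(=O)N2C(=O)OC[C@@H]2Cc3ccccc3 | intermediate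
10 | methyl (2S,3R)-3-hydroxy-8-[(1S)-1-hydroxy-2,2-dimethyl-6-methylidenecyclohexyl]-2-methyl-6-methylideneoctanoate | C=C1CCCC(C)(C)[C@@]1(O)CCC(=C)CC[C@@H](O)[C@H](C)C(=O)OC | intermediate
11 | methyl (2S,3R)-8-[(1S)-1-hydroxy-2,2-dimethyl-6-methylidenecyclohexyl]-3-(methanesulfonyloxy)-2-methyl-6-methylideneoctanoate | C=C1CCCC(C)(C)[C@@]1(O)CCC(=C)CC[C@@H](OS(C)(=O)=O)[C@H](C)C(=O)OC | intermediate
12 | methyl (2S,3R)-8-[(1S)-1-hydroxy-2,2-dimethyl-6-methylidenecyclohexyl]-3-(methanesulfonyloxy)-2,6-dimethyl-6-[(triethylsilyl)peroxy]octanoate (both C6 epimers) | C=C1CCCC(C)(C)[C@@]1(O)CCC(C)(OO[Si](CC)(CC)CC)CC[C@@H](OS(C)(=O)=O)[C@H](C)C(=O)OC | intermediate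
13 | methyl (2S)-2-[(3S,6R)-6-{2-[(1S)-1-hydroxy-2,2-dimethyl-6-methylidenecyclohexyl]ethyl}-6-methyl-1,2-dioxan-3-yl]propanoate | C=C1CCCC(C)(C)[C@@]1(O)CC[C@@]1(C)CC[C@@H]([C@H](C)C(=O)OC)OO1 | target

**Step count and risks**
Total steps: 8. Longest linear sequence: 8 (1 to 13; 5 and 8 are bought).

Most likely to fail, in this order: step 4, step 1, step 8.

Step 4 (the nickel coupling has no direct precedent with an enol triflate, acrolein and a free tertiary alcohol; homocoupling of 4 or silylation of the alcohol may intervene). The fallback sets out from 4 and comes back at 7. It uses a preformed, commercial zinc ester homoenolate in place of the nickel-bound one: Negishi coupling of 4 with (3-ethoxy-3-oxopropyl)zinc bromide (PdCl2(dppf), THF–DMA, 50 °C) gives ethyl 6-[(1S)-1-hydroxy-2,2-dimethyl-6-methylidenecyclohexyl]-4-methylidenehexanoate F3, and i-Bu2AlH (2.2 equiv, CH2Cl2, −78 °C) reduces F3 to aldehyde 7, at the cost of one extra step.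

Step 1 (dioxirane epoxidation of a fully alkyl-substituted tetrasubstituted alkene may give only moderate ee). Low ee cannot be repaired later, because the wrong ring A enantiomer gives remote diastereomers. The fallback sets out from 1 and comes back at 2, replacing catalyst control by a separable diastereomer pair. A Prelog-selective alcohol dehydrogenase (NADH, i-PrOH) reduces 1 to (2S)-4-(2,6,6-trimethylcyclohex-1-en-1-yl)butan-2-ol F1. Hydroxyl-directed epoxidation (VO(acac)2, t-BuOOH, CH2Cl2, 0 °C) gives two diastereomeric epoxy alcohols, from which (2S)-4-[(1S,6R)-2,2,6-trimethyl-7-oxabicyclo[4.1.0]heptan-1-yl]butan-2-ol F2 is separated by chromatography. Dess–Martin periodinane oxidises F2 to enantiopure 2.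

Step 8 (three concerns: base-induced β-elimination of the mesylate next to the ester instead of ring closure; competing hydroperoxysilylation of the ring A methylene; an unavoidable 1:1 mixture at C6). The fallback sets out from 9 and comes back at 13; it removes the acidic α-hydrogen during ring closure by carrying C1 as a protected alcohol.
- LiBH4 (THF–MeOH, 0 °C) cleaves 9 to (2R,3R)-8-[(1S)-1-hydroxy-2,2-dimethyl-6-methylidenecyclohexyl]-2-methyl-6-methylideneoctane-1,3-diol F4.
- TBSCl/imidazole gives (2R,3R)-1-[(tert-butyldimethylsilyl)oxy]-8-[(1S)-1-hydroxy-2,2-dimethyl-6-methylidenecyclohexyl]-2-methyl-6-methylideneoctan-3-ol F5.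
- MsCl/Et3N gives (2R,3R)-1-[(tert-butyldimethylsilyl)oxy]-8-[(1S)-1-hydroxy-2,2-dimethyl-6-methylidenecyclohexyl]-2-methyl-6-methylideneoctan-3-yl methanesulfonate F6.
- Co(thd)2/Et3SiH/O2 gives (2R,3R)-1-[(tert-butyldimethylsilyl)oxy]-8-[(1S)-1-hydroxy-2,2-dimethyl-6-methylidenecyclohexyl]-2,6-dimethyl-6-[(triethylsilyl)peroxy]octan-3-yl methanesulfonate F7 (both C6 epimers).
- Excess Bu4NF closes the ring and removes the silyl ether; after separation of the C6 epimer this gives (2R)-2-[(3S,6R)-6-{2-[(1S)-1-hydroxy-2,2-dimethyl-6-methylidenecyclohexyl]ethyl}-6-methyl-1,2-dioxan-3-yl]propan-1-ol F8.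
- TEMPO/PhI(OAc)2 in MeCN–H2O gives (2S)-2-[(3S,6R)-6-{2-[(1S)-1-hydroxy-2,2-dimethyl-6-methylidenecyclohexyl]ethyl}-6-methyl-1,2-dioxan-3-yl]propanoic acid F9, and Me3SiCHN2 in MeOH–toluene gives 13.

**Further compounds**
F1 | step 1 | (2S)-4-(2,6,6-trimethylcyclohex-1-en-1-yl)butan-2-ol | C[C@H](O)CCC1=C(C)CCCC1(C)C
F2 | step 1 | (2S)-4-[(1S,6R)-2,2,6-trimethyl-7-oxabicyclo[4.1.0]heptan-1-yl]butan-2-ol | CC1(C)CCC[C@@]2(C)O[C@@]12CC[C@H](C)O
F3 | step 4 | ethyl 6-[(1S)-1-hydroxy-2,2-dimethyl-6-methylidenecyclohexyl]-4-methylidenehexanoate | C=C1CCCC(C)(C)[C@@]1(O)CCC(=C)CCC(=O)OCC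
F4 | step 8 | (2R,3R)-8-[(1S)-1-hydroxy-2,2-dimethyl-6-methylidenecyclohexyl]-2-methyl-6-methylideneoctane-1,3-diol | C=C1CCCC(C)(C)[C@@]1(O)CCC(=C)CC[C@@H](O)[C@H](C)CO
F5 | step 8 | (2R,3R)-1-[(tert-butyldimethylsilyl)oxy]-8-[(1S)-1-hydroxy-2,2-dimethyl-6-methylidenecyclohexyl]-2-methyl-6-methylideneoctan-3-ol | C=C1CCCC(C)(C)[C@@]1(O)CCC(=C)CC[C@@H](O)[C@H](C)CO[Si](C)(C)C(C)(C)C
F6 | step 8 | (2R,3R)-1-[(tert-butyldimethylsilyl)oxy]-8-[(1S)-1-hydroxy-2,2-dimethyl-6-methylidenecyclohexyl]-2-methyl-6-methylideneoctan-3-yl methanesulfonate | C=C1CCCC(C)(C)[C@@]1(O)CCC(=C)CC[C@@H](OS(C)(=O)=O)[C@H](C)CO[Si](C)(C)C(C)(C)C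
F7 | step 8 | (2R,3R)-1-[(tert-butyldimethylsilyl)oxy]-8-[(1S)-1-hydroxy-2,2-dimethyl-6-methylidenecyclohexyl]-2,6-dimethyl-6-[(triethylsilyl)peroxy]octan-3-yl methanesulfonate (both C6 epimers) | C=C1CCCC(C)(C)[C@@]1(O)CCC(C)(OO[Si](CC)(CC)CC)CC[C@@H](OS(C)(=O)=O)[C@H](C)CO[Si](C)(C)C(C)(C)C
F8 | step 8 | (2R)-2-[(3S,6R)-6-{2-[(1S)-1-hydroxy-2,2-dimethyl-6-methylidenecyclohexyl]ethyl}-6-methyl-1,2-dioxan-3-yl]propan-1-ol | C=C1CCCC(C)(C)[C@@]1(O)CC[C@@]1(C)CC[C@@H]([C@H](C)CO)OO1
F9 | step 8 | (2S)-2-[(3S,6R)-6-{2-[(1S)-1-hydroxy-2,2-dimethyl-6-methylidenecyclohexyl]ethyl}-6-methyl-1,2-dioxan-3-yl]propanoic acid | C=C1CCCC(C)(C)[C@@]1(O)CC[C@@]1(C)CC[C@@H]([C@H](C)C(=O)O)OO1
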